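The earlier runs and the new flask are calculated with constants of no real substance, and the scatter is random.

**Slowing product.** Product in the south run reads 10% at 2.00 h and 20% at 5.00 h, with 76% of the starting material left and the partner in excess by charge. Its mean rate after 2.00 h is lower than before it. Something in the flask seems to fade with time.

in all of them: free catalyst 0.5 mol%

| flask | starting material | partner | remark |
|---|---|---|---|
| south | 0.10 M | 1.5 equiv | run made earlier |
| west | 0.40 M | 1.5 equiv | run made earlier |
| flask | 0.20 M | 1.50 equiv |  |

| run | time / h | product / % | starting material / % |
|---|---|---|---|
| south | 1.00 | 5 | 94 |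
| south | 2.00 | 10 | 86 |
| south | 3.00 | 20 | 84 |
| south | 4.00 | 19 | 78 |
| south | 5.00 | 20 | 76 |
| west | 1.00 | 17 | 81 |
| west | 2.00 | 30 | 71 |
| west | 3.00 | 42 | 60 |
| west | 4.00 | 51 | 48 |
| west | 5.00 | 54 | 46 |

(readings scatter by 2 percentage points)

1. factor on the rate of making product when 30% of the starting material are converted if free catalyst is charged twice over
2. factor on the rate when 30% of the starting material are converted if free catalyst is charged at 5 mol% instead

**Two readings.** Let the fade constant be the first-order constant with which the rate dies away. The south run gives it from the slowing between its rate up to 2.00 h and its rate after that, 0.162 h⁻¹. The west run gives it from the slowing between its early and late rates, 0.305 h⁻¹. These come from different runs and part by a factor of 1.88, with a scatter of 2 percentage points on each reading, so the constant is rough. Their mean is 0.234 h⁻¹.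

**Own reckoning.** The flask's concentration is the geometric mean of the south and west ones. The west run reaches 30% at 2.00 h, and stretching that by the root of the first-hour ratio puts the flask there at 3.69 h. With twice the catalyst, this reckoning takes the time to half, so the fade has less time to act. The factor is then 3.08. At 5 mol% the same rule gives 21.7.

**The forecast.** The forecast gives 1.9 (range 1.3 to 2.1) and 8 (range 3 to 11), on the ground “I expect a simple catalytic turnover that is first order in catalyst”. The reckoning above differs from it and stands higher.

**The result.** The flask gives 2.85 and 17.2.

    partner + catalyst intermediate A → catalyst intermediate B (k = 200 M⁻¹ h⁻¹)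
    partner → decomposed reagent (k = 0.270 h⁻¹)
    catalyst intermediate B ⇌ free catalyst + product (K = 0.990 M, k = 59.0 h⁻¹)
    starting material + free catalyst → catalyst intermediate A (k = 900 M⁻¹ h⁻¹)

**One reason.** The flask reaches 30% at 3.17 h. With that time the fade constant gives 2.90 for this flask against 2.85. For the 5 mol% flask it gives 19.5 against 17.2, an overshoot. The fade is the passing of partner into decomposed reagent. Taking that step away lowers the apparent order in free catalyst at this conversion from 2.0 to 1.0.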